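**Plan**

- Retrosynthesis: the prenyl O–CH2 bond and the ester O–CH3 bond are cut first; then the diaryl ether bond O–C6 and the C1–carboxyl bond of ring A are cut together (ring A = the benzoate ring: C1 ester carbon, C2 prenyloxy, C4 methyl, C6 aryloxy; ring B = the dimethoxy ring).
- Enabling feature: C1 lies between the two oxygen-bearing carbons C2 and C6, so C6 and C1 are the two carbons of a 3-alkoxybenzyne (C2 carries the alkoxy group). That aryne can take up the ring B phenoxide oxygen at C6 and then CO2 at C1.
- Forward: no ring is built; both benzene rings are bought. Ring A becomes a 2-silylaryl triflate from 3,5-dimethoxytoluene (steps 1–4), ring B a hindered phenol from 2,4-dimethoxybenzaldehyde (steps 5–8). The two are joined with CO2 (step 9), then esterification, deprotection and prenylation finish the route (steps 10–12).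
- Stereochemistry: none to set; the target has no stereocentre and its alkene carries two identical methyl groups.

Key step: step 9

**Route**

Step 1
Reactants: 1 3,5-dimethoxytoluene
Product: 3 2-bromo-1,3-dimethoxy-5-methylbenzene, via (2,6-dimethoxy-4-methylphenyl)lithium 2 (not isolated)
Conditions: n-BuLi, THF, 0 °C → rt; then BrCH2CH2Br, −78 °C → rt
Reagents that add atoms: 1,2-dibromoethane, BrCCBr
Why: Directed ortho-metalation removes the most acidic ring proton, the one between the two methoxy groups, and the aryllithium takes bromine from 1,2-dibromoethane with loss of ethene.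

Step 2
Reactants: 3 2-bromo-1,3-dimethoxy-5-methylbenzene
Product: 4 2-bromo-5-methylbenzene-1,3-diol
Conditions: BBr3, CH2Cl2, −78 °C → rt; then H2O
Reagents that add atoms: none
Why: BBr3 cleaves both aryl methyl ethers by Lewis-acid-assisted SN2 demethylation and leaves the aryl bromide untouched.

Step 3
Reactants: 4 2-bromo-5-methylbenzene-1,3-diol
Product: 5 2-bromo-3-(methoxymethoxy)-5-methylphenol
Conditions: MOMCl (1.0 equiv), i-Pr2NEt, CH2Cl2, 0 °C → rt
Reagents that add atoms: chloromethyl methyl ether (MOMCl), COCCl
Why: Williamson-type O-alkylation of the symmetric diol with one equivalent of MOMCl should give the mono-acetal as the main component of a statistical mixture, from which diol 4 is recovered and recycled.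

Step 4
Reactants: 5 2-bromo-3-(methoxymethoxy)-5-methylphenol
Product: 9 3-(methoxymethoxy)-5-methyl-2-(trimethylsilyl)phenyl trifluoromethanesulfonate, via aryl trimethylsilyl ether 6 (not isolated), via aryllithium 7 (not isolated), via lithium 2-silylphenoxide 8 (not isolated)
Conditions: HMDS, THF, reflux, then evaporation; n-BuLi, THF, −100 → −78 °C; Tf2O, −78 °C
Reagents that add atoms: hexamethyldisilazane (HMDS), C[Si](C)(C)N[Si](C)(C)C; trifluoromethanesulfonic anhydride (Tf2O), O=S(=O)(OS(=O)(=O)C(F)(F)F)C(F)(F)F
Why: O-silylation, bromine–lithium exchange and retro-Brook 1,3-O→C silyl shift put the trimethylsilyl group on the former C–Br carbon, and the lithium phenoxide so released is triflated in the same flask, which is the standard one-pot route from 2-bromophenols to 2-silylaryl triflates.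

Step 5
Reactants: 10 2,4-dimethoxybenzaldehyde
Product: 12 2,4-dimethoxyphenol, via 2,4-dimethoxyphenyl formate 11 (not isolated)
Conditions: 30% aq. H2O2, H2SO4 (cat.), MeOH, rt
Reagents that add atoms: hydrogen peroxide, OO
Why: In this acid-catalysed Dakin oxidation the electron-rich aryl group migrates to oxygen in the peroxide adduct (Baeyer–Villiger-type shift) and the aryl formate is methanolysed in the same pot.

Step 6
Reactants: 12 2,4-dimethoxyphenol
Product: 13 2-hydroxy-3,5-dimethoxybenzaldehyde
Conditions: MgCl2, Et3N, (CH2O)n, MeCN, reflux; then 1 M HCl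
Reagents that add atoms: paraformaldehyde (formaldehyde), C=O
Why: Magnesium-phenoxide-directed ortho-formylation (Casnati–Skattebøl reaction) delivers formaldehyde within the chelate to C6, the only free ortho position, and a second equivalent of formaldehyde takes up hydride and leaves as methanol.

Step 7
Reactants: 13 2-hydroxy-3,5-dimethoxybenzaldehyde
Product: 14 2-(hydroxymethyl)-4,6-dimethoxyphenol
Conditions: NaBH4, MeOH, 0 °C; then aq. NH4Cl
Reagents that add atoms: none
Why: Hydride reduction of the aldehyde with NaBH4 is selective, the phenol and the aryl ethers being inert, and the neutral work-up spares the acid-sensitive salicyl alcohol.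

Step 8
Reactants: 14 2-(hydroxymethyl)-4,6-dimethoxyphenol
Product: 15 2,4-dimethoxy-6-(triisopropylsilyloxymethyl)phenol
Conditions: TIPSCl (1.05 equiv), imidazole, DMF, 0 °C
Reagents that add atoms: chlorotriisopropylsilane (TIPSCl), CC(C)[Si](Cl)(C(C)C)C(C)C
Why: Chemoselective silylation is expected because the bulky silyl chloride reacts with the unhindered primary hydroxyl much faster than with a phenol that is flanked by two ortho substituents and hydrogen-bonded to the neighbouring methoxy oxygen.

Step 9
Reactants: 9 3-(methoxymethoxy)-5-methyl-2-(trimethylsilyl)phenyl trifluoromethanesulfonate; 15 2,4-dimethoxy-6-(triisopropylsilyloxymethyl)phenol; 16 carbon dioxide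
Product: 20 2-[2,4-dimethoxy-6-(triisopropylsilyloxymethyl)phenoxy]-6-(methoxymethoxy)-4-methylbenzoic acid, via potassium phenoxide 17 (not isolated), via 3-(methoxymethoxy)-5-methylbenzyne 18 (not isolated), via aryl potassium adduct 19 (not isolated)
Conditions: 15 (1.3 equiv), KH (1.3 equiv), THF, 0 °C; then CO2 (1 atm), KF, 18-crown-6, slow addition of 9 (1.0 equiv), THF, 0 °C → rt; then 0.5 M HCl, 0 °C
Reagents that add atoms: none
Why: Proposed new method: fluoride removes the trimethylsilyl group of 9 and loss of triflate gives aryne 18, the crown-ether-separated phenoxide 17 adds to the aryne carbon remote from the methoxymethoxy group so that the charge of 19 sits on the carbon ortho to that inductively withdrawing, cation-chelating oxygen, and this anion is carboxylated by CO2 in aprotic THF that holds no O–H or N–H acid. The closest known reaction types are the three-component coupling of arynes, amines and CO2 to anthranilic acids with KF and 18-crown-6 in THF, the fluoride-mediated O-arylation of hindered phenols with silylaryl triflates, and the intramolecular acylation of the same kind of 2-aryloxyaryl anion in aryne–salicylate xanthone syntheses. No ring closes and no stereocentre forms. The step needs addition of the phenoxide at C6 and not at C1, which the 3-alkoxy group of the aryne secures, and carboxylation ahead of protonation, which is secured by pre-forming the phenoxide with KH and by leaving out acetonitrile. Reversible carbonate formation between 17 and CO2 should only buffer the phenoxide, because the free phenoxide is the stronger nucleophile and the carbonate reverts as it is consumed. The doubly ortho-substituted carboxylate product is kept from a second arylation by running the phenoxide in slight excess over 9.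

Step 10
Reactants: 20 2-[2,4-dimethoxy-6-(triisopropylsilyloxymethyl)phenoxy]-6-(methoxymethoxy)-4-methylbenzoic acid
Product: 21 methyl 2-[2,4-dimethoxy-6-(triisopropylsilyloxymethyl)phenoxy]-6-(methoxymethoxy)-4-methylbenzoate
Conditions: MeI, K2CO3, DMF, rt
Reagents that add atoms: iodomethane, CI
Why: SN2 O-methylation of the carboxylate takes place at the unhindered methyl iodide and is therefore insensitive to the two ortho substituents that would block a Fischer esterification.

Step 11
Reactants: 21 methyl 2-[2,4-dimethoxy-6-(triisopropylsilyloxymethyl)phenoxy]-6-(methoxymethoxy)-4-methylbenzoate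
Product: 22 methyl 2-hydroxy-6-[2-(hydroxymethyl)-4,6-dimethoxyphenoxy]-4-methylbenzoate
Conditions: HCl (2 M in MeOH), 40 °C
Reagents that add atoms: none
Why: Acid-catalysed acetal exchange removes the methoxymethyl group as dimethoxymethane and acid methanolysis cleaves the primary silyl ether, while the benzylic hydroxyl should survive because both methoxy groups are meta to its carbon and cannot stabilise a benzylic cation.

Step 12
Reactants: 22 methyl 2-hydroxy-6-[2-(hydroxymethyl)-4,6-dimethoxyphenoxy]-4-methylbenzoate; 23 1-bromo-3-methylbut-2-ene (prenyl bromide)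
Product: 24 methyl 2-[2-(hydroxymethyl)-4,6-dimethoxyphenoxy]-4-methyl-6-[(3-methylbut-2-en-1-yl)oxy]benzoate
Conditions: K2CO3, acetone, reflux
Reagents that add atoms: none
Why: In this Williamson etherification K2CO3 deprotonates only the phenol and not the benzylic alcohol, and the phenoxide displaces bromide from the primary allylic carbon by SN2.

**Compound list**

1 | 3,5-dimethoxytoluene | COc1cc(C)cc(OC)c1 | starting material
2 | (2,6-dimethoxy-4-methylphenyl)lithium | [Li]c1c(OC)cc(C)cc1OC | intermediate
3 | 2-bromo-1,3-dimethoxy-5-methylbenzene | COc1cc(C)cc(OC)c1Br | intermediate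
4 | 2-bromo-5-methylbenzene-1,3-diol | Cc1cc(O)c(Br)c(O)c1 | intermediate
5 | 2-bromo-3-(methoxymethoxy)-5-methylphenol | COCOc1cc(C)cc(O)c1Br | intermediate
6 | [2-bromo-3-(methoxymethoxy)-5-methylphenoxy]trimethylsilane | COCOc1cc(C)cc(O[Si](C)(C)C)c1Br | intermediate
7 | [2-(methoxymethoxy)-4-methyl-6-(trimethylsilyloxy)phenyl]lithium | COCOc1cc(C)cc(O[Si](C)(C)C)c1[Li] | intermediate
8 | lithium 3-(methoxymethoxy)-5-methyl-2-(trimethylsilyl)phenoxide | [Li+].COCOc1cc(C)cc([O-])c1[Si](C)(C)C | intermediate
9 | 3-(methoxymethoxy)-5-methyl-2-(trimethylsilyl)phenyl trifluoromethanesulfonate | COCOc1cc(C)cc(OS(=O)(=O)C(F)(F)F)c1[Si](C)(C)C | intermediate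
10 | 2,4-dimethoxybenzaldehyde | COc1ccc(C=O)c(OC)c1 | starting material
11 | 2,4-dimethoxyphenyl formate | COc1ccc(OC=O)c(OC)c1 | intermediate
12 | 2,4-dimethoxyphenol | COc1ccc(O)c(OC)c1 | intermediate
13 | 2-hydroxy-3,5-dimethoxybenzaldehyde | COc1cc(C=O)c(O)c(OC)c1 | intermediate
14 | 2-(hydroxymethyl)-4,6-dimethoxyphenol | COc1cc(CO)c(O)c(OC)c1 | intermediate
15 | 2,4-dimethoxy-6-(triisopropylsilyloxymethyl)phenol | COc1cc(CO[Si](C(C)C)(C(C)C)C(C)C)c(O)c(OC)c1 | intermediate
16 | carbon dioxide | O=C=O | starting material
17 | potassium 2,4-dimethoxy-6-(triisopropylsilyloxymethyl)phenoxide | [K+].COc1cc(CO[Si](C(C)C)(C(C)C)C(C)C)c([O-])c(OC)c1 | intermediate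
18 | 3-(methoxymethoxy)-5-methylbenzyne | COCOC1=CC(C)=CC#C1 | intermediate
19 | {2-[2,4-dimethoxy-6-(triisopropylsilyloxymethyl)phenoxy]-6-(methoxymethoxy)-4-methylphenyl}potassium | [K]c1c(OCOC)cc(C)cc1Oc1c(CO[Si](C(C)C)(C(C)C)C(C)C)cc(OC)cc1OC | intermediate
20 | 2-[2,4-dimethoxy-6-(triisopropylsilyloxymethyl)phenoxy]-6-(methoxymethoxy)-4-methylbenzoic acid | OC(=O)c1c(OCOC)cc(C)cc1Oc1c(CO[Si](C(C)C)(C(C)C)C(C)C)cc(OC)cc1OC | intermediate
21 | methyl 2-[2,4-dimethoxy-6-(triisopropylsilyloxymethyl)phenoxy]-6-(methoxymethoxy)-4-methylbenzoate | COC(=O)c1c(OCOC)cc(C)cc1Oc1c(CO[Si](C(C)C)(C(C)C)C(C)C)cc(OC)cc1OC | intermediate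
22 | methyl 2-hydroxy-6-[2-(hydroxymethyl)-4,6-dimethoxyphenoxy]-4-methylbenzoate | COC(=O)c1c(O)cc(C)cc1Oc1c(CO)cc(OC)cc1OC | intermediate
23 | 1-bromo-3-methylbut-2-ene (prenyl bromide) | CC(C)=CCBr | starting material
24 | methyl 2-[2-(hydroxymethyl)-4,6-dimethoxyphenoxy]-4-methyl-6-[(3-methylbut-2-en-1-yl)oxy]benzoate | COC(=O)c1c(OCC=C(C)C)cc(C)cc1Oc1c(CO)cc(OC)cc1OC | target

**Step count**

Total: 12 steps. Longest linear sequence: 8 steps (steps 1–4 then 9–12; the ring B branch, steps 5–8 then 9–12, is equally long).

**Steps most likely to fail**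

Step 9. The aryl anion 19 may be protonated before it meets CO2, the phenoxide may be held back as its carbonate, or fluoride may attack the silyl ether, so that the carboxyl group is not installed. The fallback uses known chemistry in two operations and sets out from 9 and 15. Conventional fluoride-mediated O-arylation (CsF, MeCN, rt), in which the aryl anion is deliberately protonated, should give the diaryl ether 1-[2,4-dimethoxy-6-(triisopropylsilyloxymethyl)phenoxy]-3-(methoxymethoxy)-5-methylbenzene F1. Directed ortho-metalation with n-BuLi (THF, −78 → −20 °C) is then expected at the ring A C–H flanked by the methoxymethoxy and aryloxy oxygens, the strongest directing pair in the molecule, though the ring B C–H between the two methoxy groups may compete. This gives {2-[2,4-dimethoxy-6-(triisopropylsilyloxymethyl)phenoxy]-6-(methoxymethoxy)-4-methylphenyl}lithium F2. Quenching with CO2 and acidifying with cold dilute HCl rejoins the route at acid 20.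

Step 3. The second hydroxyl is alkylated at much the same rate as the first, so over-alkylation and unreacted diol accompany the mono-ether and throughput is low. The fallback desymmetrises through the silyl shift instead of through partial alkylation and sets out from 4. HMDS gives 2-bromo-5-methyl-1,3-bis(trimethylsilyloxy)benzene F3. n-BuLi (THF, −78 °C) effects bromine–lithium exchange to [4-methyl-2,6-bis(trimethylsilyloxy)phenyl]lithium F4. Its retro-Brook shift moves exactly one silyl group to carbon and frees exactly one oxygen, as lithium 5-methyl-2-(trimethylsilyl)-3-(trimethylsilyloxy)phenoxide F5. MOMCl alkylates this single phenoxide to [2-(methoxymethoxy)-4-methyl-6-(trimethylsilyloxy)phenyl]trimethylsilane F6. K2CO3 in MeOH removes the remaining O-silyl group to give 3-(methoxymethoxy)-5-methyl-2-(trimethylsilyl)phenol F7. Triflation (Tf2O, pyridine, CH2Cl2, 0 °C) comes back to the route at 9, so steps 3 and 4 are both replaced.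

Step 11. While the acetal and the silyl ether are removed, the acid may solvolyse the freed benzylic hydroxyl to its methyl ether, or silyl cleavage may stay incomplete. The fallback never exposes the free benzylic alcohol to acid and sets out from 21. Selective acetal cleavage with ZnBr2 and n-PrSH (CH2Cl2, 0 °C), which spares silyl ethers, should give methyl 2-[2,4-dimethoxy-6-(triisopropylsilyloxymethyl)phenoxy]-6-hydroxy-4-methylbenzoate F8. Prenylation with 23 (K2CO3, acetone, reflux) gives methyl 2-[2,4-dimethoxy-6-(triisopropylsilyloxymethyl)phenoxy]-4-methyl-6-[(3-methylbut-2-en-1-yl)oxy]benzoate F9. Desilylation with Bu4NF buffered with AcOH (THF, 0 °C) then comes back to the route at the target 24, so steps 11 and 12 are replaced.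

**Further compounds**

F1 | step 9 | 1-[2,4-dimethoxy-6-(triisopropylsilyloxymethyl)phenoxy]-3-(methoxymethoxy)-5-methylbenzene | COCOc1cc(C)cc(Oc2c(CO[Si](C(C)C)(C(C)C)C(C)C)cc(OC)cc2OC)c1
F2 | step 9 | {2-[2,4-dimethoxy-6-(triisopropylsilyloxymethyl)phenoxy]-6-(methoxymethoxy)-4-methylphenyl}lithium | [Li]c1c(OCOC)cc(C)cc1Oc1c(CO[Si](C(C)C)(C(C)C)C(C)C)cc(OC)cc1OC
F3 | step 3 | 2-bromo-5-methyl-1,3-bis(trimethylsilyloxy)benzene | Cc1cc(O[Si](C)(C)C)c(Br)c(O[Si](C)(C)C)c1
F4 | step 3 | [4-methyl-2,6-bis(trimethylsilyloxy)phenyl]lithium | Cc1cc(O[Si](C)(C)C)c([Li])c(O[Si](C)(C)C)c1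
F5 | step 3 | lithium 5-methyl-2-(trimethylsilyl)-3-(trimethylsilyloxy)phenoxide | [Li+].Cc1cc([O-])c([Si](C)(C)C)c(O[Si](C)(C)C)c1
F6 | step 3 | [2-(methoxymethoxy)-4-methyl-6-(trimethylsilyloxy)phenyl]trimethylsilane | COCOc1cc(C)cc(O[Si](C)(C)C)c1[Si](C)(C)C
F7 | step 3 | 3-(methoxymethoxy)-5-methyl-2-(trimethylsilyl)phenol | COCOc1cc(C)cc(O)c1[Si](C)(C)C
F8 | step 11 | methyl 2-[2,4-dimethoxy-6-(triisopropylsilyloxymethyl)phenoxy]-6-hydroxy-4-methylbenzoate | COC(=O)c1c(O)cc(C)cc1Oc1c(CO[Si](C(C)C)(C(C)C)C(C)C)cc(OC)cc1OC
F9 | step 11 | methyl 2-[2,4-dimethoxy-6-(triisopropylsilyloxymethyl)phenoxy]-4-methyl-6-[(3-methylbut-2-en-1-yl)oxy]benzoate | COC(=O)c1c(OCC=C(C)C)cc(C)cc1Oc1c(CO[Si](C(C)C)(C(C)C)C(C)C)cc(OC)cc1OC
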